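(The numbers in the tables stem from a simulated flask from invented constants; noise was put on by code.)

**The vessel.** This closed, stirred vessel turns starting material and coupling partner into product under free catalyst, at one temperature.

| setting | Saturday's | Wednesday's | Sunday's | Thursday's | Monday's |
|---|---|---|---|---|---|
| starting material | 200 mM | 80.0 mM | 200 mM | 400 mM | 80.0 mM |
| coupling partner | 220 mM | 100 mM | 220 mM | 220 mM | 88.0 mM |
| free catalyst | 10.0 mM | 10.0 mM | 15.0 mM | 10.0 mM | 10.0 mM |
| time |  |  |  |  | 89 h |

- Saturday's run (time / h: [product] / mM): 15: 62.7; 30: 88.6; 44: 106.1; 59: 111.1; 74: 116.8; 89: 125.8
- Wednesday's run (time / h: [product] / mM): 15: 30.5; 30: 43.5; 44: 52.4; 59: 56.9; 74: 57.7; 89: 55.9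
- Sunday's run (time / h: [product] / mM): 15: 84.6; 30: 117.4; 44: 133.7; 59: 143.7; 74: 146.3; 89: 148.2
- Thursday's run (time / h: [product] / mM): 15: 83.0; 30: 122.3; 44: 137.4; 59: 144.6; 74: 147.2; 89: 152.1

(scatter of a reading: 2 mM)

- Overall: starting material + coupling partner -> product, with free catalyst as catalyst.
- Constant volume, constant temperature.
- Readings of a species count what is bound in complexes too.
- "The second partner" is coupling partner.
- An order is taken over about fifteen percent of the charge, up and down.

- order of the initial rate in [starting material], near the charge of the Saturday's run, the rate being that where two percent of its starting material are product (one fixed amount of product, the same in the runs compared)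
- order of the initial rate in [coupling partner], near the charge of the Saturday's run, the rate being that where two percent of its starting material are product
- product in the Monday's run at 89 h, as a share of the starting material charged

**The stall.** Wednesday's flask stops climbing: its last three readings average 56.8 mM. I work with fractions left. Let f_S and f_R be the fractions of starting material and coupling partner not yet in product. On Wednesday they are 0.290 and 0.432.

**The budget.** For a rate proportional to both partners, ln(f_R/f_S) divided by the difference of the charges grows steadily with time. I call this W. Wednesday's flask stalls at 20.0 L mol⁻¹, and that is its budget: the second-order extent a flask reaches before it stops.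

**Monday's flask.** Starting material is the limiting reagent here, at 80.0 mM against 88.0 mM of coupling partner. Its starting material and catalyst match Wednesday's, at 80.0 mM and 10.0 mM, but its coupling partner is lower, 88.0 mM against 100 mM. Spending the same budget is therefore my assumption, and I test it below. Then f_R/f_S reaches 1.17, which gives 52.5 mM of product, or 65.6%.

**The weak link.** W is no constant of the catalyst. Saturday's flask, with larger charges, reaches only 7.17 L mol⁻¹ by 89 h, less than Wednesday's. If W went inversely with the partner charge, Monday's budget would be 22.7 L mol⁻¹, giving 54.9 mM, or 68.6%. I commit to 65.6%, with that figure as the upper edge.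

**The forecast.** It gives 0.55 and 0.55 for the orders and 66% for Monday. It chose to “keep Wednesday's integrated second-order extent at the stall”, the same reckoning as mine.

**The result.** The flask gives 0.51, 0.53 and 67.5%.

    free catalyst + starting material → catalyst-substrate complex (8.136 L mol⁻¹ h⁻¹)
    catalyst-substrate complex + coupling partner → product + free catalyst (5.940 L mol⁻¹ h⁻¹)
    coupling partner → lost reagent (0.01789 h⁻¹)
    free catalyst + coupling partner → spent catalyst + coupling partner (0.4644 L mol⁻¹ h⁻¹)

**The budget again.** The step that loses coupling partner has a half-life of 38.7 h. Monday's 67.5% corresponds to W = 21.6 L mol⁻¹, which is 1.08 times Wednesday's budget. Carrying the budget over held the catalyst charge fixed at 10.0 mM. A changed catalyst charge moves it: Sunday's W at 89 h is 11.6 L mol⁻¹, or 1.62 times Saturday's, on 1.50 times the catalyst.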